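**Retrosynthetic overview**
1. Numbering (germacrane): C1 ketone, C2=C3 enol ether, C4(Me, C15)=C5, C6–O (lactone), C7, C8–OAng, C9H2, C10(Me, C14)–O, C11=C13, C12 lactone C=O. Ring A is the γ-lactone, ring B the ten-membered carbocycle C1–C10, ring C the 3(2H)-furanone O/C3/C2/C1/C10.
2. Enabling feature: C3 is a carbonyl-level carbon flanked only by sp2 carbons (C4 of the Z-alkene and C2), and it sits 1,4 to the tertiary C10–O. Ring C is therefore a constitutional isomer of the 4-hydroxy-2-ynone C3(=O)–C2≡C1–C10(OH), and C3 itself can be excised as CO.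
3. Final one-pot event: vinyl iodide C4–I, CO and the terminal alkyne C2–H close ring B. An amine/water-mediated 1,3-carbonyl transposition then closes ring C. C11=C13 is stored as a Mannich base and released in the last step.
4. Seco precursor: ring A comes from a reagent-controlled syn-aldol/lactonisation of a γ-keto ester (C12–C11–C7–C8(=O)–C9–C10) with (Z)-3-iodobut-2-enal (C6–C5–C4, C15). C8 is set by Felkin–Anh reduction and C10 by catalytic asymmetric propargylation of an ynone.
5. Ring order: A (step 7), then B and C in step 12, with C last.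

Key step: step 12

Assumption: the sense of induction of the borane in step 7 is assigned by analogy with simpler substrates, and the catalyst in step 3 is used as the enantiomer that delivers the drawn configuration. Both are available as either antipode.

**Step 1**
Reactants: 1 but-2-yn-1-ol
Product: 3 (Z)-3-iodobut-2-en-1-ol, via cyclic alkenylalanate 2 (not isolated)
Conditions: Red-Al, THF, 0 °C to rt; then I2, −78 to 0 °C
Reagents that add atoms: iodine, II
Why: Hydroxyl-directed trans-hydroalumination of the propargylic alcohol places Al on the distal alkyne carbon inside a five-membered alanate, and iodinolysis with retention should give the Z-iodide (hydroalumination–iodination).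

**Step 2**
Reactants: 3 (Z)-3-iodobut-2-en-1-ol
Product: 4 (Z)-3-iodobut-2-enal
Conditions: activated MnO2, CH2Cl2, rt, dark
Reagents that add atoms: none
Why: Neutral MnO2 oxidation of an allylic alcohol should leave the C–I bond and the Z geometry untouched, provided the aldehyde is used at once.

**Step 3**
Reactants: 5 4-(trimethylsilyl)but-3-yn-2-one; 6 allenylboronic acid pinacol ester
Product: 8 (R)-3-methyl-1-(trimethylsilyl)hexa-1,5-diyn-3-ol, via borate ester 7 (not isolated)
Conditions: 3,3′-Br2-BINOL (10 mol %, enantiomer giving the R alcohol), t-BuOH, toluene, rt to 40 °C; aq. NaHCO3 work-up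
Reagents that add atoms: none
Why: Diol-catalysed asymmetric propargylation of a ketone with an allenylboronate (SE2′, closed six-membered transition state on the chiral boronate) adds 1,2 to the ynone and should set C10 as R by telling the linear silylalkynyl group from methyl.

**Step 4**
Reactants: 8 (R)-3-methyl-1-(trimethylsilyl)hexa-1,5-diyn-3-ol
Product: 9 (R)-triethylsilyl ether of 8
Conditions: TESOTf, 2,6-lutidine, CH2Cl2, −78 to 0 °C
Reagents that add atoms: triethylsilyl triflate, CC[Si](CC)(CC)OS(=O)(=O)C(F)(F)F
Why: Silyl triflate silylation is the standard way to protect a hindered tertiary alcohol, and it touches neither alkyne nor C10.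

**Step 5**
Reactants: 9 (R)-triethylsilyl ether of 8; 10 ethyl diazoacetate
Product: 11 ethyl (R)-6-methyl-6-(triethylsilyloxy)-8-(trimethylsilyl)octa-3,7-diynoate
Conditions: CuI (5 mol %), MeCN, rt
Reagents that add atoms: none
Why: Copper(I)-catalysed coupling of a terminal alkyne with a diazoacetate (formal C(sp)–H insertion) should give the 3-alkynoate under base-free conditions, and only the free alkyne (C7) can react.

**Step 6**
Reactants: 11 ethyl (R)-6-methyl-6-(triethylsilyloxy)-8-(trimethylsilyl)octa-3,7-diynoate
Product: 12 ethyl (R)-6-methyl-4-oxo-6-(triethylsilyloxy)-8-(trimethylsilyl)oct-7-ynoate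
Conditions: NaAuCl4·2H2O (2 mol %), EtOH–H2O, rt
Reagents that add atoms: water, O
Why: Gold-catalysed hydration of a 3-alkynoate with participation of the neighbouring ester carbonyl puts the oxygen on the alkyne carbon remote from the ester (C8), while the silylated alkyne lacks this assistance and should stay intact.

**Step 7**
Reactants: 12 ethyl (R)-6-methyl-4-oxo-6-(triethylsilyloxy)-8-(trimethylsilyl)oct-7-ynoate; 4 (Z)-3-iodobut-2-enal
Product: 15 (6S,7S,10R)-keto lactone, via (Z)-enol borinate 13 (not isolated), via syn-aldol hydroxy ester 14 (not isolated)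
Conditions: (−)-Ipc2BOTf, i-Pr2NEt, CH2Cl2, −78 °C; 4, −78 to −20 °C; H2O2, MeOH, pH 7 buffer, 0 °C; then PPTS (cat.), CH2Cl2, rt
Reagents that add atoms: none
Why: In this diisopinocampheylboron-mediated syn-aldol reaction the bulky borane enolises the less hindered C7 side to the Z-enolate, the chair transition state gives the syn relation C6/C7, the Ipc ligands direct attack to the si face of 4, and the C6 hydroxyl then lactonises onto C12 to the trans-lactone, which is also the thermodynamic C7 epimer.

**Step 8**
Reactants: 15 (6S,7S,10R)-keto lactone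
Product: 16 (6S,7R,8R,10R)-hydroxy lactone
Conditions: L-Selectride, THF, −78 °C; AcOH quench at −78 °C
Reagents that add atoms: none
Why: In this Felkin–Anh reduction with a bulky non-chelating hydride, C6 is the large group, C11 the medium group and H the small group at C7, so attack anti to C6 should give 8R, while the cold acidic quench prevents migration of the lactone to O8.

**Step 9**
Reactants: 16 (6S,7R,8R,10R)-hydroxy lactone
Product: 18 (6S,7R,8R,10R,11R)-α-(dimethylaminomethyl) lactone, via dilithio alkoxide enolate 17 (not isolated)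
Conditions: LiHMDS (2.2 equiv), THF, −78 °C; Me2N=CH2+ I−, −78 to −20 °C; H2O
Reagents that add atoms: Eschenmoser's salt, C=[N+](C)C.[I-]
Why: Mannich alkylation of the kinetic lactone enolate should occur anti to the C7 side chain, and the temporary C11 stereocentre masks the later C11=C13 alkene.

**Step 10**
Reactants: 18 (6S,7R,8R,10R,11R)-α-(dimethylaminomethyl) lactone; 19 angelic acid
Product: 21 C8 angelate of 18, via angelic trichlorobenzoic anhydride 20 (not isolated)
Conditions: 19, 2,4,6-Cl3C6H2COCl, Et3N, toluene, rt; then 18, 75 °C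
Reagents that add atoms: none
Why: Yamaguchi-type mixed-anhydride esterification run without a nucleophilic catalyst is the known stereoconservative way to make angelates, and the C8–O bond is not broken.

**Step 11**
Reactants: 21 C8 angelate of 18
Product: 22 seco iodo-alkynol (6S,7R,8R,10R,11R)
Conditions: TBAF, AcOH, THF, 0 °C to rt
Reagents that add atoms: none
Why: Buffered fluoride should cleave both the alkynyl C–Si bond and the tertiary O–Si bond, and the buffer protects the lactone, the angelate and the Mannich base.

**Step 12**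
Reactants: 22 seco iodo-alkynol (6S,7R,8R,10R,11R)
Product: 25 13-(dimethylamino)-11,13-dihydro-15-deoxybudlein A, via macrocyclic ynone 23 (not isolated), via macrocyclic enaminone 24 (not isolated)
Conditions: PdCl2(PPh3)2 (10 mol %), CuI (10 mol %), Et3N, CO (1 atm), THF, 40 °C, 22 added over 12 h (final 1 mM); then Et2NH, rt; then AcOH–H2O, 40 °C
Reagents that add atoms: carbon monoxide, [C-]#[O+]; water, O
Why: Proposed new method: Pd(0) inserts into the (Z)-C4–I bond with retention, CO inserts, the copper acetylide of C2 is transferred and reductive elimination closes the ten-membered carbocycle as ynone 23, so that CO becomes C3. Et2NH then adds to C1, the β-carbon of the strained ynone, to give the (E)-enaminone 24 with C10–OH held next to C3=O, and aqueous acid brings about hemiketalisation, loss of the CO-derived oxygen as water and hydrolysis of the C1 iminium ion to the C1 ketone. The closest known reaction types are the intermolecular Pd-catalysed carbonylative coupling of aryl or vinyl iodides with tertiary propargylic alcohols that ends in 3(2H)-furanones, the amine-mediated isomerisation of 4-hydroxy-2-ynones to 3(2H)-furanones and the carbonylative Stille macrocyclisation; the medium-ring transannular combination is what is new. Modes of closure: carbocycle by C2–C3 reductive elimination from an eleven-membered acyl(alkynyl)palladacycle, furanone by 5-exo-trig attack of O–C10 on the C3 carbonyl followed by dehydration. No stereocentre is formed: the C10–O bond is never broken, so C10 stays R as set in step 3, and the 4Z geometry is that of the iodide. The step needs carbonylative over direct coupling (the direct product would be a far more strained nine-membered 1,3-enyne), ring closure over oligomerisation (slow addition at 1 mM, with the Z-alkene, the trans-lactone and the quaternary C10 folding the chain) and no six-membered acylpalladation onto C11=C13, which is excluded because that alkene is stored as the Mannich base.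

**Step 13**
Reactants: 25 13-(dimethylamino)-11,13-dihydro-15-deoxybudlein A
Product: 27 15-deoxybudlein A, via trimethylammonium iodide 26 (not isolated)
Conditions: MeI, THF, rt; then aq. NaHCO3, EtOAc, rt
Reagents that add atoms: none
Why: Quaternisation of the Mannich base and mild E1cB (Hofmann-type) elimination is the standard release of an α-methylene-γ-lactone, it removes the C11 stereocentre, and it should not affect the furanone or the angelate.

**Compound list**
1 | but-2-yn-1-ol | CC#CCO | starting material
2 | sodium cyclic (Z)-alkenylalanate of 1 | CC1=CCO[Al-]1(OCCOC)OCCOC.[Na+] | intermediate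
3 | (Z)-3-iodobut-2-en-1-ol | OC/C=C(/C)I | intermediate
4 | (Z)-3-iodobut-2-enal | O=C/C=C(/C)I | intermediate
5 | 4-(trimethylsilyl)but-3-yn-2-one | CC(=O)C#C[Si](C)(C)C | starting material
6 | allenylboronic acid pinacol ester | C=C=CB1OC(C)(C)C(C)(C)O1 | starting material
7 | (R)-pinacol borate ester of 8 | C#CC[C@@](C)(OB1OC(C)(C)C(C)(C)O1)C#C[Si](C)(C)C | intermediate
8 | (R)-3-methyl-1-(trimethylsilyl)hexa-1,5-diyn-3-ol | C#CC[C@@](C)(O)C#C[Si](C)(C)C | intermediate
9 | (R)-3-methyl-3-(triethylsilyloxy)-1-(trimethylsilyl)hexa-1,5-diyne | C#CC[C@@](C)(O[Si](CC)(CC)CC)C#C[Si](C)(C)C | intermediate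
10 | ethyl diazoacetate | CCOC(=O)C=[N+]=[N-] | starting material
11 | ethyl (R)-6-methyl-6-(triethylsilyloxy)-8-(trimethylsilyl)octa-3,7-diynoate | CCOC(=O)CC#CC[C@@](C)(O[Si](CC)(CC)CC)C#C[Si](C)(C)C | intermediate
12 | ethyl (R)-6-methyl-4-oxo-6-(triethylsilyloxy)-8-(trimethylsilyl)oct-7-ynoate | CCOC(=O)CCC(=O)C[C@@](C)(O[Si](CC)(CC)CC)C#C[Si](C)(C)C | intermediate
13 | (Z)-enol diisopinocampheylborinate of 12 (C7=C8) | CCOC(=O)C/C=C(\OB([C@@H]1C[C@@H]2C[C@H]([C@H]1C)C2(C)C)[C@@H]1C[C@@H]2C[C@H]([C@H]1C)C2(C)C)C[C@@](C)(O[Si](CC)(CC)CC)C#C[Si](C)(C)C | intermediate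
14 | (6S,7S,10R)-syn-aldol hydroxy keto ester | CCOC(=O)C[C@@H]([C@H](O)/C=C(/C)I)C(=O)C[C@@](C)(O[Si](CC)(CC)CC)C#C[Si](C)(C)C | intermediate
15 | (6S,7S,10R)-keto lactone: trans-γ-lactone with (Z)-2-iodoprop-1-enyl on C6 and the C8 acyl chain on C7 | C1C(=O)O[C@H](/C=C(/C)I)[C@H]1C(=O)C[C@@](C)(O[Si](CC)(CC)CC)C#C[Si](C)(C)C | intermediate
16 | (6S,7R,8R,10R)-hydroxy lactone | C1C(=O)O[C@H](/C=C(/C)I)[C@H]1[C@H](O)C[C@@](C)(O[Si](CC)(CC)CC)C#C[Si](C)(C)C | intermediate
17 | dilithio C8-alkoxide lactone enolate of 16 | [Li]OC1=C[C@H]([C@H](O[Li])C[C@@](C)(O[Si](CC)(CC)CC)C#C[Si](C)(C)C)[C@@H](/C=C(/C)I)O1 | intermediate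
18 | (6S,7R,8R,10R,11R)-α-(dimethylaminomethyl) hydroxy lactone | CN(C)C[C@@H]1C(=O)O[C@H](/C=C(/C)I)[C@H]1[C@H](O)C[C@@](C)(O[Si](CC)(CC)CC)C#C[Si](C)(C)C | intermediate
19 | angelic acid, (Z)-2-methylbut-2-enoic acid | C/C=C(/C)C(=O)O | starting material
20 | angelic 2,4,6-trichlorobenzoic anhydride | C/C=C(/C)C(=O)OC(=O)c1c(Cl)cc(Cl)cc1Cl | intermediate
21 | (6S,7R,8R,10R,11R)-C8 angelate, bis-silylated | CN(C)C[C@@H]1C(=O)O[C@H](/C=C(/C)I)[C@H]1[C@H](OC(=O)/C(C)=C\C)C[C@@](C)(O[Si](CC)(CC)CC)C#C[Si](C)(C)C | intermediate
22 | (6S,7R,8R,10R,11R)-seco iodo-alkynol: vinyl iodide, free C10–OH, terminal alkyne | CN(C)C[C@@H]1C(=O)O[C@H](/C=C(/C)I)[C@H]1[C@H](OC(=O)/C(C)=C\C)C[C@@](C)(O)C#C | intermediate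
23 | (6R,7R,8R,10R,11R)-ten-membered 4Z-en-1-yn-3-one with C10–OH | CN(C)C[C@@H]1C(=O)O[C@@H]2/C=C(/C)C(=O)C#C[C@](C)(O)C[C@@H](OC(=O)/C(C)=C\C)[C@@H]12 | intermediate
24 | (1E,4Z)-1-(diethylamino) macrocyclic dienone with C10–OH | CN(C)C[C@@H]1C(=O)O[C@@H]2/C=C(/C)C(=O)/C=C(N(CC)CC)\[C@](C)(O)C[C@@H](OC(=O)/C(C)=C\C)[C@@H]12 | intermediate
25 | (6R,7R,8R,10R,11R)-13-(dimethylamino)-11,13-dihydro-15-deoxybudlein A | CN(C)C[C@@H]1C(=O)O[C@@H]2/C=C(/C)C3=CC(=O)[C@@](C)(C[C@@H](OC(=O)/C(C)=C\C)[C@@H]12)O3 | intermediate
26 | N-methyl ammonium iodide of 25 | C[N+](C)(C)C[C@@H]1C(=O)O[C@@H]2/C=C(/C)C3=CC(=O)[C@@](C)(C[C@@H](OC(=O)/C(C)=C\C)[C@@H]12)O3.[I-] | intermediate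
27 | 15-deoxybudlein A (6R,7R,8R,10R; 4Z) | C=C1C(=O)O[C@@H]2/C=C(/C)C3=CC(=O)[C@@](C)(C[C@@H](OC(=O)/C(C)=C\C)[C@@H]12)O3 | target

**Total steps:** 13.
**Longest linear sequence:** 11 steps (5 → 27, steps 3–13).

**Steps most likely to fail**

**Step 12.** What may go wrong is that the acylpalladium species is captured by a second molecule (oligomerisation), or that the sequence stalls before the ten-membered ring closes.

The fallback sets out from 21 and comes back at 23, and it uses known chemistry only.
- Reductive carbonylation of the vinyl iodide (Pd(PPh3)4, CO, slow Bu3SnH; the alkyne is still silylated) gives the silylated (Z)-enal F1.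
- TBAF/AcOH gives the free alkynol enal F2.
- NIS with catalytic AgNO3 in acetone, with the amine protonated by CSA, gives the iodoalkyne enal F3.
- An intramolecular Nozaki–Hiyama–Kishi reaction (CrCl2, cat. NiCl2, THF–DMF, high dilution) closes ring B as the macrocyclic propargylic alcohol F4. Its C3 configuration is irrelevant.
- Dess–Martin oxidation gives 23, now isolated. It re-enters the route with Et2NH and then AcOH–H2O to give 25.

**Step 7.** What may go wrong is enolisation toward C9 with loss of silanolate, or insufficient facial discrimination by the borane.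

The fallback sets out from 4 and 12 and comes back at 14. It replaces the aldol by acylation followed by reduction with dynamic kinetic resolution.
- Pinnick oxidation of 4 gives (Z)-3-iodobut-2-enoic acid F5.
- DCC and C6F5OH give its pentafluorophenyl ester F6.
- Soft-enolisation C-acylation of 12 (MgBr2·OEt2, i-Pr2NEt) gives the C7-substituted 1,3-diketone F7, which is configurationally labile at C7.
- Asymmetric transfer hydrogenation (Ru–TsDPEN, HCO2H–Et3N) reduces only the conjugated C6 ketone and gives 14. PPTS then closes 14 to 15.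

**Step 8.** What may go wrong is poor facial selectivity of hydride delivery, or migration of the lactone to O8 from the alkoxide.

**Further compounds**
F1 | step 12 | silylated (Z)-enal (C4–CHO in place of C4–I in 21) | CN(C)C[C@@H]1C(=O)O[C@H](/C=C(/C)C=O)[C@H]1[C@H](OC(=O)/C(C)=C\C)C[C@@](C)(O[Si](CC)(CC)CC)C#C[Si](C)(C)C
F2 | step 12 | free alkynol enal | CN(C)C[C@@H]1C(=O)O[C@H](/C=C(/C)C=O)[C@H]1[C@H](OC(=O)/C(C)=C\C)C[C@@](C)(O)C#C
F3 | step 12 | iodoalkyne enal | CN(C)C[C@@H]1C(=O)O[C@H](/C=C(/C)C=O)[C@H]1[C@H](OC(=O)/C(C)=C\C)C[C@@](C)(O)C#CI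
F4 | step 12 | macrocyclic propargylic alcohol (either C3 epimer) | CN(C)C[C@@H]1C(=O)O[C@@H]2/C=C(/C)C(O)C#C[C@](C)(O)C[C@@H](OC(=O)/C(C)=C\C)[C@@H]12
F5 | step 7 | (Z)-3-iodobut-2-enoic acid | OC(=O)/C=C(/C)I
F6 | step 7 | pentafluorophenyl (Z)-3-iodobut-2-enoate | O=C(Oc1c(F)c(F)c(F)c(F)c1F)/C=C(/C)I
F7 | step 7 | C7-substituted 1,3-diketone (C7 labile, 10R) | CCOC(=O)CC(C(=O)/C=C(/C)I)C(=O)C[C@@](C)(O[Si](CC)(CC)CC)C#C[Si](C)(C)C
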